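Compound numbers used below are those of the steps and of the compound list.

## Analysis of the target

Target 19 is a flavone, a 4H-chromen-4-one in which benzo ring A is fused to pyranone ring C and a trioxygenated phenyl ring B sits on C2. It has no stereocentre, so every problem is one of constitution and of telling oxygen atoms apart. Six oxygen substituents are present in three states: methyl ethers at C3 and C4', free phenols at C5, C7 and C2', and an aryl acetate at C5'. The acetate is the sensitive group, because alkoxides, amines and even warm alcohols cleave it, so it has to be introduced late and everything after it must be neutral. Because three phenols must end up free while a fourth carries the acetyl group, O5' has to be distinguishable from O5, O7 and O2' throughout. The 3-methoxy group means that C3 must arrive as an α-methoxy carbon, and the 2'-oxygen makes the C2–C1' region crowded. The strategy rests on ring A: O1 on C8a, the C5 oxygen and the C7 oxygen all lie ortho or para to C4a, the carbon that bears the C4 carbonyl. Each of these three C–O bonds can therefore be made by displacing an acyl-activated aryl fluoride, and a 2,4,6-trifluorobenzoyl group, whose two ortho positions are equivalent, can deliver C4 and the whole of ring A.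

## Retrosynthetic reasoning

**19 ⇒ 18.** The last bonds cut are the three benzylic C–O bonds at O5, O7 and O2'. Hydrogenolysis is the one deprotection neutral enough for the aryl acetate. All three phenols that must be free are therefore carried as benzyl ethers, and the acetate is already present in 18.

**18 ⇒ 17 ⇒ 16.** Cutting the acetyl C–O bond gives phenol 17, in which O5' is the only free hydroxyl, so the acetylation needs no selectivity. This requires a fourth protecting group that is orthogonal to benzyl and stable to strong base. The allyl ether of 16 meets this, since a zerovalent palladium catalyst removes it without touching benzyl ethers or the chromone.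

**16 ⇒ 14.** The C5–O and C7–O bonds are cut back to C–F. In 14 both fluorines are ortho or para to C4a and activated by the chromone carbonyl. They are meta to each other, so the alkoxy group introduced first does not sit on a carbon that carries negative charge during the second addition. The forward reaction is a twofold SNAr with a benzylic alkoxide. Doing it after ring closure keeps the third fluorine for the ring-forming step, so three fluorines never have to be told apart.

**14 ⇒ 10 + 11 (key disconnection).** Ring C is opened at O1–C8a and the chain is cut at C3–C4. The cut falls between the only enolisable carbon of ketone 10 and the acyl carbon of acid chloride 11, and O1 becomes the former ketone oxygen of 10. The classical cut at O1–C2 would need a differentiated phenolic ring A. Here ring A needs no phenol at all, because 11 is purchased, symmetric, and brings C4, C4a–C8a and three leaving groups. The forward step must C-acylate enolate 12 to diketone 13 and then O-arylate in the same flask.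

**10 ⇒ 6 + 7.** The ketone is cut at the aryl–carbonyl bond (C1'–C2). Aryllithium 8, made from bromide 6, adds to Weinreb amide 7. The chelated adduct 9 prevents over-addition. Amide 7 supplies C2, C3 and the 3-methoxy group in one purchased piece, so no α-oxidation is needed.

**6 ⇒ 5 ⇒ 4 ⇒ 2 ⇒ 1.** The C–Br bond of 6 comes from electrophilic bromination of 5 at the position para to methoxy and ortho to benzyloxy, which is the future C1'. Ether 5 comes from phenol 4 by O-benzylation. Phenol 4 comes from aldehyde 2 by Baeyer–Villiger oxidation through formate 3, which turns the formyl carbon of vanillin 1 into the 2'-oxygen. Vanillin 1 already has the 4'-methoxy group next to a free hydroxyl, the future O5', which is allylated first. Each ring B oxygen is therefore differentiated from the first step on, with no selective protection.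

## Alternatives that were turned down

Alternative 1: Carbonylative three-component assembly.
- **Disconnection:** C4a–C4 and C4–C3, with C4 supplied by carbon monoxide A2.
- **Forward key step:** 1,5-bis(benzyloxy)-2-iodo-3-(methoxymethoxy)benzene A1, carbon monoxide A2 and 1-[2-(benzyloxy)-4-methoxy-5-(methoxymethoxy)phenyl]-2-methoxyethan-1-one A3 would be joined under Pd(dba)2 and Xantphos (zerovalent palladium) with base. Ketone A3 is the counterpart of 10 in which a methoxymethyl group stands in place of the allyl group. The product would be the open diketone 1-[2,4-bis(benzyloxy)-6-(methoxymethoxy)phenyl]-3-[2-(benzyloxy)-4-methoxy-5-(methoxymethoxy)phenyl]-2-methoxypropane-1,3-dione A4. Acid would then remove both acetals of A4 and cyclodehydrate it to 17.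
- **For it:** Every ring A oxygen is in place before the coupling, so no fluoride exchange is needed. The acid step on A4 would combine ring closure with release of O5' and reach 17 two steps sooner after the fragment union than the chosen route. No strongly basic nucleophile ever meets the chromone. On these points it is stronger.
- **Against it:** The aroylpalladium species from A1 is flanked by two ortho alkoxy groups. It must be captured at carbon by the enolate of A3, which is itself α-alkoxy-substituted and attached to an ortho-substituted aryl ring, so the C–C bond forms between two congested centres. Direct α-arylation without uptake of A2, hydrodeiodination and O-acylation are open side paths, and diketone A4 is a good ligand for palladium. No ring closes in the key step. Iodide A1 has to be made by desymmetrising a phloroglucinol derivative and iodinating it regioselectively, about three to four steps, which cancels the steps saved later. The toxic gas A2 must be handled.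
- **Comparison:** The chosen strategy makes the same C3–C4 bond without a catalyst from a purchased electrophile and closes ring C in the same flask. Its price is one later SNAr step.

Alternative 2: Biomimetic folding of a polyketide chain.
- **Disconnection:** Rings A and C are both opened, at C4a–C5 and O1–C2, and ring A is drawn from an acyclic poly-β-carbonyl chain.
- **Forward key step:** Methyl 9-[2-(benzyloxy)-4-methoxy-5-(4-methoxybenzyloxy)phenyl]-8,9-dimethoxy-3,5,7-trioxonon-8-enoate A5 would be treated with Mg(OMe)2 in methanol. The methylene flanked by two ketones (the future C4a) would attack the ester carbon (the future C5) in a Claisen condensation, and aromatisation would give the phloroglucinol ring. The new ortho phenol would then add to the β-methoxy enone and expel its methoxy group, giving 2-[2-(benzyloxy)-4-methoxy-5-(4-methoxybenzyloxy)phenyl]-5,7-dihydroxy-3-methoxy-4H-chromen-4-one A6.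
- **For it:** Two rings form in one operation under mild base. The ring A phenols of A6 arrive free, with no protecting group and no leaving-group exchange. In concept and atom economy it is stronger than the chosen route.
- **Against it:** Chain A5 has three active methylenes and four electrophilic carbonyl carbons. Aldol folding to a resorcylate-type ring and lactonisation to a pyranone ring compete with the wanted Claisen mode, and nothing in the structure beyond the magnesium template enforces the right one. Chain A5 itself needs several polyanion acylations and exists as a tautomer mixture. Most important, A6 has free O7–H (the most acidic phenol) and O5–H. Once the 4-methoxybenzyl group is removed, the 5'-acetate cannot be placed selectively. Both ring A phenols would first have to be benzylated, which leads back to 17 by a longer path.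
- **Comparison:** The chosen strategy buys ring A as an aromatic compound, so there is no folding question, and its ring A oxygens emerge already benzylated.

Alternative 3: Aryne annulation with an acylketene.
- **Disconnection:** O1–C8a and C4–C4a. Ring A is an aryne; C2, C3, C4 and ring B form an aroyl(methoxy)ketene.
- **Forward key step:** CsF would act on 3,5-bis(benzyloxy)-2-(trimethylsilyl)phenyl trifluoromethanesulfonate A7 to release 3,5-bis(benzyloxy)benzyne A8. In the same flask, 6-[5-(allyloxy)-2-(benzyloxy)-4-methoxyphenyl]-5-methoxy-2,2-dimethyl-4H-1,3-dioxin-4-one A9 would undergo thermal cycloreversion to 3-[5-(allyloxy)-2-(benzyloxy)-4-methoxyphenyl]-2-methoxy-3-oxoprop-1-en-1-one A10. The ketone oxygen of A10 would add to the carbon of A8 remote from the benzyloxy group. The resulting aryl anion, next to that benzyloxy group, would close onto the ketene carbon to give 2-[5-(allyloxy)-2-(benzyloxy)-4-methoxyphenyl]-5,7-bis(benzyloxy)-3-methoxy-4H-chromen-4-one A11. Chromone A11 is the same compound as 16.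
- **For it:** It lands directly on A11 and so on 16, one step beyond the product of the chosen key step, with no fluoride exchange. The inductive effect of the neighbouring alkoxy group steers the nucleophile to the correct carbon of A8. On these two points it is as strong or stronger.
- **Against it:** Both partners are transient and are released by different triggers, fluoride for A8 and heat for A10, so their concentrations must be matched. Acylketenes such as A10 dimerise and are captured by fluoride or traces of water. The carbonyl oxygen of A10 is a weak nucleophile for an aryne, and [2+2] addition across the ketene C=C bond competes. Triflate A7 needs about four steps (ortho-bromination, O-silylation, retro-Brook shift, triflation). Dioxinone A9 needs about three more from ring B material, under acidic acetalisation conditions that threaten the allyl and benzyl ethers.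
- **Comparison:** The chosen strategy joins two bench-stable partners in an ionic, stepwise sequence with only one possible constitution, and pays one extra step (14 → 16).

Key step: step 6

Remark: the target has no stereocentre. Intermediates 9 and 13 each have one racemic or enolisable centre and are drawn without configuration. Amide 7 and acid chloride 11 are taken as purchased.

## Route

Step 1
Reactants: 1 vanillin (4-hydroxy-3-methoxybenzaldehyde)
Product: 2 4-(allyloxy)-3-methoxybenzaldehyde
Conditions: allyl bromide, K2CO3, DMF, 50 °C
Reagents that add atoms: allyl bromide, C=CCBr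
Why: Williamson etherification of the only phenol, which the para formyl group makes acidic enough for K2CO3; this fixes the allyl group on the future O5'.

Step 2
Reactants: 2 4-(allyloxy)-3-methoxybenzaldehyde
Product: 4 4-(allyloxy)-3-methoxyphenol, via 4-(allyloxy)-3-methoxyphenyl formate 3 (not isolated)
Conditions: mCPBA, CH2Cl2, 0 °C → rt; then K2CO3 (cat.), MeOH, rt
Reagents that add atoms: mCPBA (3-chloroperoxybenzoic acid), OOC(=O)c1cccc(Cl)c1
Why: Baeyer–Villiger (Dakin-type) oxidation in which the electron-rich aryl group, para to the allyloxy donor, migrates to give formate 3, which is then methanolysed; the monosubstituted, inductively deactivated alkene of the allyl ether should epoxidise much more slowly than the aldehyde reacts.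

Step 3
Reactants: 4 4-(allyloxy)-3-methoxyphenol
Product: 5 1-(allyloxy)-4-(benzyloxy)-2-methoxybenzene
Conditions: BnBr, K2CO3, DMF, rt
Reagents that add atoms: benzyl bromide, BrCc1ccccc1
Why: Williamson etherification of the single phenol; it places the benzyl group on the future O2'.

Step 4
Reactants: 5 1-(allyloxy)-4-(benzyloxy)-2-methoxybenzene
Product: 6 1-(allyloxy)-4-(benzyloxy)-5-bromo-2-methoxybenzene
Conditions: NBS, MeCN, 0 °C, dark
Reagents that add atoms: N-bromosuccinimide, O=C1CCC(=O)N1Br
Why: Electrophilic aromatic bromination at C5, which is para to methoxy and ortho to benzyloxy and is the only doubly activated unhindered position, as expected for a 1,2,4-trialkoxybenzene; in polar MeCN ionic ring bromination should outrun any reaction at the allyl group.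

Step 5
Reactants: 6 1-(allyloxy)-4-(benzyloxy)-5-bromo-2-methoxybenzene; 7 N,2-dimethoxy-N-methylacetamide
Product: 10 1-[5-(allyloxy)-2-(benzyloxy)-4-methoxyphenyl]-2-methoxyethan-1-one, via aryllithium 8 (not isolated), via lithium hemiaminal alkoxide 9 (not isolated)
Conditions: n-BuLi, THF, −78 °C; then 7, −78 → 0 °C; 1 M HCl
Reagents that add atoms: none
Why: Bromine–lithium exchange followed by Weinreb ketone synthesis; the chelated tetrahedral adduct 9 persists until the acidic quench, so the ketone is never exposed to aryllithium 8 and no tertiary alcohol can form.

Step 6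
Reactants: 10 1-[5-(allyloxy)-2-(benzyloxy)-4-methoxyphenyl]-2-methoxyethan-1-one; 11 2,4,6-trifluorobenzoyl chloride
Product: 14 2-[5-(allyloxy)-2-(benzyloxy)-4-methoxyphenyl]-5,7-difluoro-3-methoxy-4H-chromen-4-one, via lithium enolate 12 (not isolated), via 2-methoxy-1,3-diketone 13 (not isolated)
Conditions: LiN(SiMe3)2 (2.1 equiv), THF, −78 °C; then 11 (1.05 equiv), −78 °C → rt; then 60 °C
Reagents that add atoms: none
Why: LiN(SiMe3)2 removes a proton from the only enolisable carbon of 10 to give the chelated Z lithium enolate 12, which attacks 11 at carbon (C3–C4) to give diketone 13; the second equivalent of base deprotonates 13 at once, which pulls the acylation forward and shields the product from a second acylation. On warming, the diketonate oxygen on the ring B side adds to one of the two equivalent ortho C–F carbons, the anionic σ-adduct is stabilised by the C4 carbonyl on C4a and by the two remaining fluorines, and loss of fluoride forms O1–C8a. Ring C thus closes by intramolecular addition–elimination, formally a 6-endo-trig oxa-Michael addition to the C4a=C8a bond of the aryl ketone followed by β-elimination of fluoride. The closest known reaction type is the one-pot chromone and flavone synthesis from ketone enolates and 2-fluorobenzoyl chlorides. No stereocentre is formed. The selectivity needed is C- over O-acylation, which the covalent, chelated lithium enolate in THF at −78 °C favours; an enol ester formed by O-acylation is itself an acyl donor towards remaining enolate and should be funnelled to 13. Constitution is secured by the substrate: 10 has a single α-carbon, the two ortho fluorines of 11 are homotopic, and the ring A side oxygen of the diketonate could only close a four-membered ring. The acid chloride is used in slight excess over the ketone so that no free enolate remains to attack the para fluorine of another molecule.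

Step 7
Reactants: 14 2-[5-(allyloxy)-2-(benzyloxy)-4-methoxyphenyl]-5,7-difluoro-3-methoxy-4H-chromen-4-one
Product: 16 2-[5-(allyloxy)-2-(benzyloxy)-4-methoxyphenyl]-5,7-bis(benzyloxy)-3-methoxy-4H-chromen-4-one, via 7-benzyloxy-5-fluoro monoether 15 (not isolated)
Conditions: BnOH (3 equiv), NaH (2.6 equiv), THF, 0 °C; then 14, THF–DMF, 0 → 50 °C
Reagents that add atoms: benzyl alcohol (used as its sodium alkoxide), OCc1ccccc1
Why: Twofold SNAr on a fluorochromone: C7–F (para to C4a) and C5–F (ortho to C4a) are both activated by the C4 carbonyl and are meta to each other, so the first benzyloxy group does not occupy a charge-bearing position in the second addition; in a dipolar medium the para fluoride is expected to leave first, and excess benzyl alcohol tempers the basicity so that the allyl ether is not isomerised.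

Step 8
Reactants: 16 2-[5-(allyloxy)-2-(benzyloxy)-4-methoxyphenyl]-5,7-bis(benzyloxy)-3-methoxy-4H-chromen-4-one
Product: 17 5,7-bis(benzyloxy)-2-[2-(benzyloxy)-5-hydroxy-4-methoxyphenyl]-3-methoxy-4H-chromen-4-one
Conditions: Pd(PPh3)4 (5 mol %), morpholine, THF, rt
Reagents that add atoms: none
Why: Tsuji–Trost deallylation: zerovalent palladium ionises the allyl aryl ether to a π-allyl complex and the phenoxide, and morpholine traps the allyl group irreversibly; benzyl ethers, methyl ethers and the chromone are inert.

Step 9
Reactants: 17 5,7-bis(benzyloxy)-2-[2-(benzyloxy)-5-hydroxy-4-methoxyphenyl]-3-methoxy-4H-chromen-4-one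
Product: 18 4-(benzyloxy)-5-[5,7-bis(benzyloxy)-3-methoxy-4-oxo-4H-chromen-2-yl]-2-methoxyphenyl acetate
Conditions: Ac2O, pyridine, DMAP (cat.), CH2Cl2, 0 °C → rt
Reagents that add atoms: acetic anhydride, CC(=O)OC(C)=O
Why: Nucleophile-catalysed O-acylation of the only free hydroxyl in the molecule, so no selectivity is required.

Step 10
Reactants: 18 4-(benzyloxy)-5-[5,7-bis(benzyloxy)-3-methoxy-4-oxo-4H-chromen-2-yl]-2-methoxyphenyl acetate
Product: 19 5,7,2',5'-tetrahydroxy-3,4'-dimethoxyflavone 5'-acetate [5-(5,7-dihydroxy-3-methoxy-4-oxo-4H-chromen-2-yl)-4-hydroxy-2-methoxyphenyl acetate]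
Conditions: H2 (1 atm), Pd/C (10 wt %), EtOAc–THF, rt
Reagents that add atoms: none
Why: Hydrogenolysis of three benzyl aryl ethers over Pd/C in a neutral, aprotic medium that should leave the aryl acetate intact; the tetrasubstituted C2=C3 bond of the pyranone is not expected to be reduced at atmospheric pressure if the reaction is stopped after uptake of three equivalents.

## Compound list

1 | vanillin (4-hydroxy-3-methoxybenzaldehyde) | COc1cc(C=O)ccc1O | starting material
2 | 4-(allyloxy)-3-methoxybenzaldehyde | COc1cc(C=O)ccc1OCC=C | intermediate
3 | 4-(allyloxy)-3-methoxyphenyl formate | COc1cc(OC=O)ccc1OCC=C | intermediate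
4 | 4-(allyloxy)-3-methoxyphenol | COc1cc(O)ccc1OCC=C | intermediate
5 | 1-(allyloxy)-4-(benzyloxy)-2-methoxybenzene | COc1cc(OCc2ccccc2)ccc1OCC=C | intermediate
6 | 1-(allyloxy)-4-(benzyloxy)-5-bromo-2-methoxybenzene | COc1cc(OCc2ccccc2)c(Br)cc1OCC=C | intermediate
7 | N,2-dimethoxy-N-methylacetamide | COCC(=O)N(C)OC | starting material
8 | [5-(allyloxy)-2-(benzyloxy)-4-methoxyphenyl]lithium | [Li]c1cc(OCC=C)c(OC)cc1OCc1ccccc1 | intermediate
9 | lithium 1-[5-(allyloxy)-2-(benzyloxy)-4-methoxyphenyl]-2-methoxy-1-[methoxy(methyl)amino]ethan-1-olate (racemic) | COCC([O-])(N(C)OC)c1cc(OCC=C)c(OC)cc1OCc1ccccc1.[Li+] | intermediate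
10 | 1-[5-(allyloxy)-2-(benzyloxy)-4-methoxyphenyl]-2-methoxyethan-1-one | COCC(=O)c1cc(OCC=C)c(OC)cc1OCc1ccccc1 | intermediate
11 | 2,4,6-trifluorobenzoyl chloride | O=C(Cl)c1c(F)cc(F)cc1F | starting material
12 | lithium (Z)-1-[5-(allyloxy)-2-(benzyloxy)-4-methoxyphenyl]-2-methoxyethen-1-olate | CO/C=C(/c1cc(OCC=C)c(OC)cc1OCc1ccccc1)[O-].[Li+] | intermediate
13 | 1-[5-(allyloxy)-2-(benzyloxy)-4-methoxyphenyl]-2-methoxy-3-(2,4,6-trifluorophenyl)propane-1,3-dione (present as its lithium enolate; C2 not configurationally defined) | COC(C(=O)c1c(F)cc(F)cc1F)C(=O)c1cc(OCC=C)c(OC)cc1OCc1ccccc1 | intermediate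
14 | 2-[5-(allyloxy)-2-(benzyloxy)-4-methoxyphenyl]-5,7-difluoro-3-methoxy-4H-chromen-4-one | COc1cc(OCc2ccccc2)c(-c2oc3cc(F)cc(F)c3c(=O)c2OC)cc1OCC=C | intermediate
15 | 2-[5-(allyloxy)-2-(benzyloxy)-4-methoxyphenyl]-7-(benzyloxy)-5-fluoro-3-methoxy-4H-chromen-4-one | COc1cc(OCc2ccccc2)c(-c2oc3cc(OCc4ccccc4)cc(F)c3c(=O)c2OC)cc1OCC=C | intermediate
16 | 2-[5-(allyloxy)-2-(benzyloxy)-4-methoxyphenyl]-5,7-bis(benzyloxy)-3-methoxy-4H-chromen-4-one | COc1cc(OCc2ccccc2)c(-c2oc3cc(OCc4ccccc4)cc(OCc4ccccc4)c3c(=O)c2OC)cc1OCC=C | intermediate
17 | 5,7-bis(benzyloxy)-2-[2-(benzyloxy)-5-hydroxy-4-methoxyphenyl]-3-methoxy-4H-chromen-4-one | COc1cc(OCc2ccccc2)c(-c2oc3cc(OCc4ccccc4)cc(OCc4ccccc4)c3c(=O)c2OC)cc1O | intermediate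
18 | 4-(benzyloxy)-5-[5,7-bis(benzyloxy)-3-methoxy-4-oxo-4H-chromen-2-yl]-2-methoxyphenyl acetate | COc1cc(OCc2ccccc2)c(-c2oc3cc(OCc4ccccc4)cc(OCc4ccccc4)c3c(=O)c2OC)cc1OC(C)=O | intermediate
19 | 5,7,2',5'-tetrahydroxy-3,4'-dimethoxyflavone 5'-acetate | COc1cc(O)c(-c2oc3cc(O)cc(O)c3c(=O)c2OC)cc1OC(C)=O | target

## Step count and least certain steps

Total step count: 10. Longest linear sequence: 10 steps (1 → 19); 7 and 11 are purchased.

**Step 6 (key step).**
- **What may go wrong:** O-acylation of the α-alkoxy enolate may compete with C-acylation. The tightly chelated lithium diketonate may cyclise only sluggishly. Residual enolate may attack the para fluorine of another molecule.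
- **Fallback:** This sets out from 10 and returns at 14, and replaces the acylation by an aldol addition so that the C/O question does not arise. Enolate 12 (one equivalent of LiN(SiMe3)2, THF, −78 °C) is added to purchased 2,4,6-trifluorobenzaldehyde. This should give 1-[5-(allyloxy)-2-(benzyloxy)-4-methoxyphenyl]-3-hydroxy-2-methoxy-3-(2,4,6-trifluorophenyl)propan-1-one F1 as a racemic mixture of diastereomers. Dess–Martin oxidation of F1 should give diketone 13, which is isolated this time. K2CO3 in DMF at rt to 60 °C should then close ring C to 14, a potassium diketonate in a dipolar solvent being more nucleophilic than the lithium chelate.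

**Step 7.**
- **What may go wrong:** The hindered peri C5–F may exchange incompletely. The alkoxide may add reversibly at C2 and open the pyranone ring. The base may shift the allyl double bond into conjugation with oxygen.
- **Fallback:** This sets out from 14 and returns at 16, and treats the two fluorides separately. One equivalent of sodium benzyloxide at 0 °C should stop at 15, which is isolated. The remaining fluoride is displaced by a small α-effect oxygen nucleophile (acetohydroxamic acid, K2CO3, DMSO, 80 °C). This should proceed through N-({2-[5-(allyloxy)-2-(benzyloxy)-4-methoxyphenyl]-7-(benzyloxy)-3-methoxy-4-oxo-4H-chromen-5-yl}oxy)acetamide F2, which fragments in the flask by a Lossen-type rearrangement. The product should be 2-[5-(allyloxy)-2-(benzyloxy)-4-methoxyphenyl]-7-(benzyloxy)-5-hydroxy-3-methoxy-4H-chromen-4-one F3. Benzylation of the chelated 5-hydroxyl of F3 (BnBr, K2CO3, DMF, 70 °C) should give 16.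

**Step 5.**
- **What may go wrong:** Aryllithium 8 may be quenched by proton transfer from the α-methylene of 7 or from its own benzylic ether position. The ortho-benzyloxy aryllithium may rearrange on warming. Either path amounts to loss of the carbanion before it meets the amide.
- **Fallback:** This sets out from 5 and returns at 10, and avoids the aryllithium altogether. Vilsmeier–Haack formylation of 5 (POCl3, DMF, then aqueous NaOAc) should occur at the same position as the bromination and give 5-(allyloxy)-2-(benzyloxy)-4-methoxybenzaldehyde F4. Methoxymethylmagnesium chloride F5 is prepared from chloromethyl methyl ether and Mg in THF at −25 °C and added to F4. This should give racemic 1-[5-(allyloxy)-2-(benzyloxy)-4-methoxyphenyl]-2-methoxyethan-1-ol F6. Dess–Martin oxidation of F6 should give 10.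

**Step 10.**
- **What may go wrong:** The C2=C3 bond may be reduced on prolonged exposure. The hindered 5-O-benzyl group may cleave slowly. The aryl acetate may be lost if a protic solvent is used.
- **Fallback:** This sets out from 18 and returns at 19. It uses Lewis-acid debenzylation in place of hydrogenation: BCl3 with pentamethylbenzene as cation scavenger in CH2Cl2 at −78 °C. This should cleave the three benzyl ethers while leaving the ester and the methyl ethers untouched at that temperature. It makes no new compound, which is entered below as F0 with no structure.

## Further compounds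

F1 | step 6 | 1-[5-(allyloxy)-2-(benzyloxy)-4-methoxyphenyl]-3-hydroxy-2-methoxy-3-(2,4,6-trifluorophenyl)propan-1-one (racemic, mixture of diastereomers) | COC(C(O)c1c(F)cc(F)cc1F)C(=O)c1cc(OCC=C)c(OC)cc1OCc1ccccc1
F2 | step 7 | N-({2-[5-(allyloxy)-2-(benzyloxy)-4-methoxyphenyl]-7-(benzyloxy)-3-methoxy-4-oxo-4H-chromen-5-yl}oxy)acetamide | COc1cc(OCc2ccccc2)c(-c2oc3cc(OCc4ccccc4)cc(ONC(C)=O)c3c(=O)c2OC)cc1OCC=C
F3 | step 7 | 2-[5-(allyloxy)-2-(benzyloxy)-4-methoxyphenyl]-7-(benzyloxy)-5-hydroxy-3-methoxy-4H-chromen-4-one | COc1cc(OCc2ccccc2)c(-c2oc3cc(OCc4ccccc4)cc(O)c3c(=O)c2OC)cc1OCC=C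
F4 | step 5 | 5-(allyloxy)-2-(benzyloxy)-4-methoxybenzaldehyde | COc1cc(OCc2ccccc2)c(C=O)cc1OCC=C
F5 | step 5 | methoxymethylmagnesium chloride | COC[Mg]Cl
F6 | step 5 | 1-[5-(allyloxy)-2-(benzyloxy)-4-methoxyphenyl]-2-methoxyethan-1-ol (racemic) | COCC(O)c1cc(OCC=C)c(OC)cc1OCc1ccccc1
F0 | step 10 | none | none
A1 | alternative 1 | 1,5-bis(benzyloxy)-2-iodo-3-(methoxymethoxy)benzene | COCOc1cc(OCc2ccccc2)cc(OCc2ccccc2)c1I
A2 | alternative 1 | carbon monoxide | [C-]#[O+]
A3 | alternative 1 | 1-[2-(benzyloxy)-4-methoxy-5-(methoxymethoxy)phenyl]-2-methoxyethan-1-one | COCC(=O)c1cc(OCOC)c(OC)cc1OCc1ccccc1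
A4 | alternative 1 | 1-[2,4-bis(benzyloxy)-6-(methoxymethoxy)phenyl]-3-[2-(benzyloxy)-4-methoxy-5-(methoxymethoxy)phenyl]-2-methoxypropane-1,3-dione (racemic, enolisable) | COCOc1cc(OCc2ccccc2)cc(OCc2ccccc2)c1C(=O)C(OC)C(=O)c1cc(OCOC)c(OC)cc1OCc1ccccc1
A5 | alternative 2 | methyl 9-[2-(benzyloxy)-4-methoxy-5-(4-methoxybenzyloxy)phenyl]-8,9-dimethoxy-3,5,7-trioxonon-8-enoate (alkene geometry not defined) | COC(=O)CC(=O)CC(=O)CC(=O)C(OC)=C(OC)c1cc(OCc2ccc(OC)cc2)c(OC)cc1OCc1ccccc1
A6 | alternative 2 | 2-[2-(benzyloxy)-4-methoxy-5-(4-methoxybenzyloxy)phenyl]-5,7-dihydroxy-3-methoxy-4H-chromen-4-one | COc1cc(OCc2ccccc2)c(-c2oc3cc(O)cc(O)c3c(=O)c2OC)cc1OCc1ccc(OC)cc1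
A7 | alternative 3 | 3,5-bis(benzyloxy)-2-(trimethylsilyl)phenyl trifluoromethanesulfonate | C[Si](C)(C)c1c(OS(=O)(=O)C(F)(F)F)cc(OCc2ccccc2)cc1OCc1ccccc1
A8 | alternative 3 | 3,5-bis(benzyloxy)benzyne (1,2-didehydro-3,5-bis(benzyloxy)benzene) | C1#CC(OCc2ccccc2)=CC(OCc2ccccc2)=C1
A9 | alternative 3 | 6-[5-(allyloxy)-2-(benzyloxy)-4-methoxyphenyl]-5-methoxy-2,2-dimethyl-4H-1,3-dioxin-4-one | COC1=C(c2cc(OCC=C)c(OC)cc2OCc2ccccc2)OC(C)(C)OC1=O
A10 | alternative 3 | 3-[5-(allyloxy)-2-(benzyloxy)-4-methoxyphenyl]-2-methoxy-3-oxoprop-1-en-1-one | COC(=C=O)C(=O)c1cc(OCC=C)c(OC)cc1OCc1ccccc1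
A11 | alternative 3 | 2-[5-(allyloxy)-2-(benzyloxy)-4-methoxyphenyl]-5,7-bis(benzyloxy)-3-methoxy-4H-chromen-4-one | COc1cc(OCc2ccccc2)c(-c2oc3cc(OCc4ccccc4)cc(OCc4ccccc4)c3c(=O)c2OC)cc1OCC=C
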